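**Retrosynthetic overview**
- Bleochrin A ⇐ hydrogenolysis of three benzyl ethers, desilylation and one O-methylation of a resorcinol mono-silyl ether whose only free phenol sits between two benzyl groups.
- Ring A is not taken from an arene. It is built last by a Danheiser benzannulation of a 3,4-disubstituted cyclobutenone with a siloxyalkyne, so every substituent position is fixed by connectivity, not by aromatic substitution selectivity.
- The cyclobutenone ⇐ Ghosez keteniminium–alkyne [2+2] between a 3-arylpropanamide and a 4-aryl-but-1-yne that already carries ring B and the two-carbon bridge.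
- The ring B butyne ⇐ Suzuki benzylation of a formylarylboronic acid, then reduction, bromination and propargylation.
- Ring order: ring B and the three 4-oxyphenyl rings are bought; the four-membered ring is formed in step 6 and ring A in step 9.

Assumption: the target SMILES has no stereocentre and no stereogenic double bond, so Bleochrin A is achiral and the "single enantiomer" is the compound itself; the one stereocentre that appears on the way (C4 of the cyclobutenone) is racemic and disappears on aromatisation.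

Abbreviations in names: Bn = benzyl; PBB = 4-(benzyloxy)benzyl (CH2–C6H4–OBn, para); ArB = 5-(benzyloxy)-2-(PBB)phenyl (protected ring B); TIPS = triisopropylsilyl; CDI = 1,1'-carbonyldiimidazole.

**Step 1**
Reactants: 1 (4-benzyloxy-2-formylphenyl)boronic acid; 2 4-(benzyloxy)benzyl chloride
Product: 3 5-(benzyloxy)-2-(PBB)benzaldehyde
Conditions: Pd(OAc)2 (2 mol %), PPh3 (4 mol %), K3PO4·H2O, toluene, 80 °C
Reagents that add atoms: none
Why: Suzuki–Miyaura sp3–sp2 cross-coupling, in which zerovalent palladium inserts readily into the benzylic C–Cl bond, the formyl group is tolerated and phosphate in toluene avoids solvolysis of the electron-rich benzyl chloride.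

**Step 2**
Reactants: 3 5-(benzyloxy)-2-(PBB)benzaldehyde
Product: 4 [5-(benzyloxy)-2-(PBB)phenyl]methanol
Conditions: NaBH4, MeOH/THF, 0 °C
Reagents that add atoms: none
Why: Chemoselective borohydride reduction of the aldehyde to the primary benzylic alcohol, with benzyl ethers and the diarylmethane inert.

**Step 3**
Reactants: 4 [5-(benzyloxy)-2-(PBB)phenyl]methanol
Product: 5 4-(benzyloxy)-2-(bromomethyl)-1-(PBB)benzene
Conditions: PBr3, CH2Cl2, 0 °C
Reagents that add atoms: phosphorus tribromide, BrP(Br)Br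
Why: Alcohol-to-bromide substitution through the phosphite ester (SN2), which is fast for a primary benzylic alcohol and leaves aryl benzyl ethers untouched at 0 °C.

**Step 4**
Reactants: 5 4-(benzyloxy)-2-(bromomethyl)-1-(PBB)benzene; 6 1-(trimethylsilyl)prop-1-yne
Product: 9 4-(ArB)but-1-yne, via propargyllithium 7 (not isolated), via silyl alkyne 8 (not isolated)
Conditions: 6, n-BuLi, THF, −78 °C; then 5, −78 to 0 °C; then K2CO3 (cat.), MeOH, 25 °C
Reagents that add atoms: none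
Why: Corey–Kirst propargylation, in which 3-lithio-1-(trimethylsilyl)propyne alkylates the benzylic bromide at its propargylic carbon (the silyl group suppresses allenyl products) and methanolysis then frees the terminal alkyne.

**Step 5**
Reactants: 10 3-[4-(benzyloxy)phenyl]propanoic acid
Product: 12 3-[4-(benzyloxy)phenyl]-N,N-dimethylpropanamide, via acyl imidazolide 11 (not isolated)
Conditions: CDI, THF, 25 °C; then Me2NH (2 M in THF), 25 °C
Reagents that add atoms: dimethylamine, CNC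
Why: Amide formation by acyl substitution through the acyl imidazolide, giving the tertiary amide needed for keteniminium generation.

**Step 6**
Reactants: 12 3-[4-(benzyloxy)phenyl]-N,N-dimethylpropanamide; 9 4-(ArB)but-1-yne
Product: 15 4-(PBB)-3-[2-(ArB)ethyl]cyclobut-2-en-1-one (racemic), via keteniminium triflate 13 (not isolated), via cyclobuteniminium triflate 14 (not isolated)
Conditions: Tf2O, 2,4,6-collidine, ClCH2CH2Cl, −20 to 80 °C; then H2O, 25 °C
Reagents that add atoms: water, O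
Why: Ghosez keteniminium–alkyne [2+2] cycloaddition, in which the terminal alkyne carbon attacks the central carbon of the aldo-keteniminium ion so that the chain ends at C3 and the PBB group at C4 after iminium hydrolysis, the new C4 stereocentre being racemic and erased in step 9.

**Step 7**
Reactants: 2 4-(benzyloxy)benzyl chloride; 16 ethynylmagnesium bromide
Product: 17 1-(benzyloxy)-4-(prop-2-yn-1-yl)benzene
Conditions: CuBr·SMe2 (10 mol %), THF, 60 °C
Reagents that add atoms: none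
Why: Copper-catalysed sp–sp3 substitution of the activated benzylic chloride by the ethynyl Grignard reagent gives the propargyl arene.

**Step 8**
Reactants: 17 1-(benzyloxy)-4-(prop-2-yn-1-yl)benzene
Product: 20 triisopropyl({3-[4-(benzyloxy)phenyl]prop-1-yn-1-yl}oxy)silane, via lithium acetylide 18 (not isolated), via lithium ynolate 19 (not isolated)
Conditions: n-BuLi, THF, −78 °C; t-BuOOLi (from t-BuOOH + LiN(SiMe3)2), −78 to 0 °C; TIPSOTf, −78 to 0 °C
Reagents that add atoms: tert-butyl hydroperoxide, CC(C)(C)OO; triisopropylsilyl trifluoromethanesulfonate, CC(C)[Si](OS(=O)(=O)C(F)(F)F)(C(C)C)C(C)C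
Why: Julia-type oxidation of the lithium acetylide by electrophilic oxygen transfer from lithium tert-butyl peroxide gives the ynolate, which the bulky silyl triflate traps on oxygen as an isolable silyl ynol ether.

**Step 9**
Reactants: 15 4-(PBB)-3-[2-(ArB)ethyl]cyclobut-2-en-1-one; 20 triisopropyl({3-[4-(benzyloxy)phenyl]prop-1-yn-1-yl}oxy)silane
Product: 25 2,6-bis(PBB)-3-[2-(ArB)ethyl]-5-[(triisopropylsilyl)oxy]phenol, via vinylketene 21 (not isolated), via vinylcyclobutenone 22 (not isolated), via dienylketene 23 (not isolated), via cyclohexadienone 24 (not isolated)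
Conditions: 20 (1.3 equiv), toluene, 85 °C then 110 °C
Reagents that add atoms: none
Why: Danheiser benzannulation, a pericyclic cascade of 4π ring opening to the vinylketene, regioselective [2+2] with the siloxyalkyne (its benzyl-bearing carbon bonds to the ketene carbonyl carbon), 4π opening, 6π electrocyclisation and tautomerisation, which places all five ring A substituents by connectivity and leaves no stereocentre.

**Step 10**
Reactants: 25 2,6-bis(PBB)-3-[2-(ArB)ethyl]-5-[(triisopropylsilyl)oxy]phenol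
Product: 26 triisopropyl{2,4-bis(PBB)-5-[2-(ArB)ethyl]-3-methoxyphenoxy}silane
Conditions: MeI, K2CO3, acetone, 50 °C
Reagents that add atoms: iodomethane, CI
Why: Williamson O-methylation of the only free phenol, the other ring A oxygen being blocked as the silyl ether, which fixes the methoxy group between the two benzyl groups.

**Step 11**
Reactants: 26 triisopropyl{2,4-bis(PBB)-5-[2-(ArB)ethyl]-3-methoxyphenoxy}silane
Product: 27 2,4-bis(PBB)-5-[2-(ArB)ethyl]-3-methoxyphenol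
Conditions: Bu4NF, AcOH, THF, 0 to 25 °C
Reagents that add atoms: none
Why: Fluoride-induced cleavage of the aryl silyl ether, buffered with acetic acid so the phenoxide is protonated at once, with benzyl and methyl ethers untouched.

**Step 12**
Reactants: 27 2,4-bis(PBB)-5-[2-(ArB)ethyl]-3-methoxyphenol
Product: 28 Bleochrin A
Conditions: H2 (1 atm), 10% Pd/C, EtOAc/MeOH, 25 °C
Reagents that add atoms: none
Why: Heterogeneous catalytic hydrogenolysis of the three aryl benzyl ethers, under which the diarylmethane C–C bonds, the bibenzyl bridge and the methyl ether are stable and no stereocentre is involved.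

**Compound list**
1 | (4-benzyloxy-2-formylphenyl)boronic acid | OB(O)c1ccc(OCc2ccccc2)cc1C=O | starting material
2 | 4-(benzyloxy)benzyl chloride | ClCc1ccc(OCc2ccccc2)cc1 | starting material
3 | 5-(benzyloxy)-2-(PBB)benzaldehyde | O=Cc1cc(OCc2ccccc2)ccc1Cc1ccc(OCc2ccccc2)cc1 | intermediate
4 | [5-(benzyloxy)-2-(PBB)phenyl]methanol | OCc1cc(OCc2ccccc2)ccc1Cc1ccc(OCc2ccccc2)cc1 | intermediate
5 | 4-(benzyloxy)-2-(bromomethyl)-1-(PBB)benzene | BrCc1cc(OCc2ccccc2)ccc1Cc1ccc(OCc2ccccc2)cc1 | intermediate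
6 | 1-(trimethylsilyl)prop-1-yne | CC#C[Si](C)(C)C | starting material
7 | 3-lithio-1-(trimethylsilyl)prop-1-yne (propargyllithium) | [Li]CC#C[Si](C)(C)C | intermediate
8 | trimethyl[4-(ArB)but-1-yn-1-yl]silane | C[Si](C)(C)C#CCCc1cc(OCc2ccccc2)ccc1Cc1ccc(OCc2ccccc2)cc1 | intermediate
9 | 4-(ArB)but-1-yne | C#CCCc1cc(OCc2ccccc2)ccc1Cc1ccc(OCc2ccccc2)cc1 | intermediate
10 | 3-[4-(benzyloxy)phenyl]propanoic acid | OC(=O)CCc1ccc(OCc2ccccc2)cc1 | starting material
11 | 1-{3-[4-(benzyloxy)phenyl]propanoyl}imidazole | O=C(CCc1ccc(OCc2ccccc2)cc1)n1ccnc1 | intermediate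
12 | 3-[4-(benzyloxy)phenyl]-N,N-dimethylpropanamide | CN(C)C(=O)CCc1ccc(OCc2ccccc2)cc1 | intermediate
13 | N-{3-[4-(benzyloxy)phenyl]prop-1-en-1-ylidene}-N-methylmethanaminium triflate (keteniminium salt) | C[N+](C)=C=CCc1ccc(OCc2ccccc2)cc1.[O-]S(=O)(=O)C(F)(F)F | intermediate
14 | cyclobuteniminium triflate: 15 with C=N(+)Me2 in place of C=O (racemic) | C[N+](C)=C1C=C(CCc2cc(OCc3ccccc3)ccc2Cc2ccc(OCc3ccccc3)cc2)C1Cc1ccc(OCc2ccccc2)cc1.[O-]S(=O)(=O)C(F)(F)F | intermediate
15 | 4-(PBB)-3-[2-(ArB)ethyl]cyclobut-2-en-1-one (racemic) | O=C1C=C(CCc2cc(OCc3ccccc3)ccc2Cc2ccc(OCc3ccccc3)cc2)C1Cc1ccc(OCc2ccccc2)cc1 | intermediate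
16 | ethynylmagnesium bromide | C#C[Mg]Br | starting material
17 | 1-(benzyloxy)-4-(prop-2-yn-1-yl)benzene | C#CCc1ccc(OCc2ccccc2)cc1 | intermediate
18 | {3-[4-(benzyloxy)phenyl]prop-1-yn-1-yl}lithium | [Li]C#CCc1ccc(OCc2ccccc2)cc1 | intermediate
19 | lithium 3-[4-(benzyloxy)phenyl]prop-1-yn-1-olate (ynolate) | [Li]OC#CCc1ccc(OCc2ccccc2)cc1 | intermediate
20 | triisopropyl({3-[4-(benzyloxy)phenyl]prop-1-yn-1-yl}oxy)silane | CC(C)[Si](OC#CCc1ccc(OCc2ccccc2)cc1)(C(C)C)C(C)C | intermediate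
21 | (3E)-5-[4-(benzyloxy)phenyl]-3-[2-(ArB)ethyl]penta-1,3-dien-1-one (vinylketene) | O=C=C/C(CCc1cc(OCc2ccccc2)ccc1Cc1ccc(OCc2ccccc2)cc1)=C/Cc1ccc(OCc2ccccc2)cc1 | intermediate
22 | 2-(PBB)-3-[(triisopropylsilyl)oxy]-4-{(E)-1-[2-(ArB)ethyl]-3-[4-(benzyloxy)phenyl]prop-1-en-1-yl}cyclobut-2-en-1-one (racemic) | O=C1C(Cc2ccc(OCc3ccccc3)cc2)=C(O[Si](C(C)C)(C(C)C)C(C)C)C1/C(CCc1cc(OCc2ccccc2)ccc1Cc1ccc(OCc2ccccc2)cc1)=C/Cc1ccc(OCc2ccccc2)cc1 | intermediate
23 | dienylketene: 2-(PBB)-3-[(triisopropylsilyl)oxy]-5-[2-(ArB)ethyl]-7-[4-(benzyloxy)phenyl]hepta-1,3,5-trien-1-one, ketene carbon and C5 cis across C3=C4, C5=C6 (E) | O=C=C(Cc1ccc(OCc2ccccc2)cc1)/C(O[Si](C(C)C)(C(C)C)C(C)C)=C\C(CCc1cc(OCc2ccccc2)ccc1Cc1ccc(OCc2ccccc2)cc1)=C\Cc1ccc(OCc2ccccc2)cc1 | intermediate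
24 | 2,6-bis(PBB)-5-[2-(ArB)ethyl]-3-[(triisopropylsilyl)oxy]cyclohexa-2,4-dien-1-one (racemic keto tautomer of 25) | O=C1C(Cc2ccc(OCc3ccccc3)cc2)=C(O[Si](C(C)C)(C(C)C)C(C)C)C=C(CCc2cc(OCc3ccccc3)ccc2Cc2ccc(OCc3ccccc3)cc2)C1Cc1ccc(OCc2ccccc2)cc1 | intermediate
25 | 2,6-bis(PBB)-3-[2-(ArB)ethyl]-5-[(triisopropylsilyl)oxy]phenol | Oc1c(Cc2ccc(OCc3ccccc3)cc2)c(O[Si](C(C)C)(C(C)C)C(C)C)cc(CCc2cc(OCc3ccccc3)ccc2Cc2ccc(OCc3ccccc3)cc2)c1Cc1ccc(OCc2ccccc2)cc1 | intermediate
26 | triisopropyl{2,4-bis(PBB)-5-[2-(ArB)ethyl]-3-methoxyphenoxy}silane | COc1c(Cc2ccc(OCc3ccccc3)cc2)c(O[Si](C(C)C)(C(C)C)C(C)C)cc(CCc2cc(OCc3ccccc3)ccc2Cc2ccc(OCc3ccccc3)cc2)c1Cc1ccc(OCc2ccccc2)cc1 | intermediate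
27 | 2,4-bis(PBB)-5-[2-(ArB)ethyl]-3-methoxyphenol | COc1c(Cc2ccc(OCc3ccccc3)cc2)c(O)cc(CCc2cc(OCc3ccccc3)ccc2Cc2ccc(OCc3ccccc3)cc2)c1Cc1ccc(OCc2ccccc2)cc1 | intermediate
28 | Bleochrin A, 5-{2-[5-hydroxy-2-(4-hydroxybenzyl)phenyl]ethyl}-2,4-bis(4-hydroxybenzyl)-3-methoxyphenol (achiral) | COc1c(Cc2ccc(O)cc2)c(O)cc(CCc2cc(O)ccc2Cc2ccc(O)cc2)c1Cc1ccc(O)cc1 | target

**Totals**
Total step count: 12. Longest linear sequence: 9 steps (steps 1, 2, 3, 4, 6, 9, 10, 11, 12, from boronic acid 1 to 28).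

**Three steps most likely to fail**

Step 9 (benzannulation). The 4-substituted cyclobutenone 15 may divert at the vinylketene stage or close slowly. The fallback sets out from alkyne 9 and puts the third benzyl group on after the annulation. Dichloroketene cycloaddition (Cl3CCOCl, Zn(Cu), Et2O) gives 4,4-dichloro-3-[2-(ArB)ethyl]cyclobut-2-en-1-one F1. Dechlorination (Zn, AcOH, TMEDA, EtOH) gives 3-[2-(ArB)ethyl]cyclobut-2-en-1-one F2, the classical substrate type for this annulation. Heating F2 with siloxyalkyne 20 in toluene gives 2-(PBB)-5-[2-(ArB)ethyl]-3-[(triisopropylsilyl)oxy]phenol F3. Magnesium-mediated ortho-formylation (MgCl2, Et3N, paraformaldehyde, MeCN, 80 °C) can only reach the single free ortho position and gives 3-(PBB)-6-[2-(ArB)ethyl]-2-hydroxy-4-[(triisopropylsilyl)oxy]benzaldehyde F4. Addition of 4-(benzyloxy)phenylmagnesium bromide (THF, 0 °C) gives the racemic diaryl carbinol F5, and ionic hydrogenation (Et3SiH, CF3CO2H, CH2Cl2, −20 °C) returns to the route at 25.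

Step 6 (keteniminium–alkyne [2+2]). The aldo-keteniminium ion may be intercepted by the electron-rich arenes or react sluggishly with the alkyne. The fallback sets out from aldehyde 3 and acid 10 and builds the cyclobutenone by ketene–ethoxyacetylene cycloaddition followed by organolithium addition. Wittig methylenation of 3 (Ph3PCH3Br, KOt-Bu, THF) gives 4-(benzyloxy)-2-ethenyl-1-(PBB)benzene F6. Hydroboration–oxidation (9-BBN, THF; NaOH, H2O2) gives 2-(ArB)ethanol F7, and iodination (I2, PPh3, imidazole, CH2Cl2) gives 4-(benzyloxy)-2-(2-iodoethyl)-1-(PBB)benzene F8. Separately, acid 10 is converted ((COCl)2, cat. DMF, CH2Cl2) to 3-[4-(benzyloxy)phenyl]propanoyl chloride F9. With Et3N and ethoxyacetylene in Et2O this passes through [4-(benzyloxy)benzyl]ketene F10 to racemic 4-(PBB)-3-ethoxycyclobut-2-en-1-one F11. Iodine–lithium exchange on F8 (t-BuLi, 2 equiv, Et2O, −78 °C) gives [2-(ArB)ethyl]lithium F12, which adds to the carbonyl of F11 to give 4-(PBB)-3-ethoxy-1-[2-(ArB)ethyl]cyclobut-2-en-1-ol F13. Dilute aqueous HCl in THF hydrolyses the enol ether with loss of water and returns to the route at 15.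

Step 8 (acetylide oxidation and O-silylation). The doubly activated propargylic CH2 may interfere with the oxidation, or the ynol ether may be lost on isolation. The fallback sets out from chloride 2 and reaches the same ynolate by the Kowalski ester rearrangement. Methoxycarbonylation (PdCl2(PPh3)2, CO 1 atm, MeOH, K2CO3, THF) gives methyl [4-(benzyloxy)phenyl]acetate F14, an ester that can also be bought. Treatment with CH2Br2 and lithium 2,2,6,6-tetramethylpiperidide (THF, −78 °C), then LiN(SiMe3)2, gives lithium 3-[4-(benzyloxy)phenyl]-1,1-dibromoprop-1-en-2-olate F15. n-BuLi (−78 to 25 °C) triggers bromine–lithium exchange and 1,2-shift, returning to the route at lithium ynolate 19, which is silylated (TIPSCl) to 20.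

**Further compounds**
F1 | step 9 | 4,4-dichloro-3-[2-(ArB)ethyl]cyclobut-2-en-1-one | O=C1C=C(CCc2cc(OCc3ccccc3)ccc2Cc2ccc(OCc3ccccc3)cc2)C1(Cl)Cl
F2 | step 9 | 3-[2-(ArB)ethyl]cyclobut-2-en-1-one | O=C1C=C(CCc2cc(OCc3ccccc3)ccc2Cc2ccc(OCc3ccccc3)cc2)C1
F3 | step 9 | 2-(PBB)-5-[2-(ArB)ethyl]-3-[(triisopropylsilyl)oxy]phenol | Oc1cc(CCc2cc(OCc3ccccc3)ccc2Cc2ccc(OCc3ccccc3)cc2)cc(O[Si](C(C)C)(C(C)C)C(C)C)c1Cc1ccc(OCc2ccccc2)cc1
F4 | step 9 | 3-(PBB)-6-[2-(ArB)ethyl]-2-hydroxy-4-[(triisopropylsilyl)oxy]benzaldehyde | O=Cc1c(O)c(Cc2ccc(OCc3ccccc3)cc2)c(O[Si](C(C)C)(C(C)C)C(C)C)cc1CCc1cc(OCc2ccccc2)ccc1Cc1ccc(OCc2ccccc2)cc1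
F5 | step 9 | 2-{[4-(benzyloxy)phenyl](hydroxy)methyl}-6-(PBB)-3-[2-(ArB)ethyl]-5-[(triisopropylsilyl)oxy]phenol (racemic) | OC(c1ccc(OCc2ccccc2)cc1)c1c(O)c(Cc2ccc(OCc3ccccc3)cc2)c(O[Si](C(C)C)(C(C)C)C(C)C)cc1CCc1cc(OCc2ccccc2)ccc1Cc1ccc(OCc2ccccc2)cc1
F6 | step 6 | 4-(benzyloxy)-2-ethenyl-1-(PBB)benzene | C=Cc1cc(OCc2ccccc2)ccc1Cc1ccc(OCc2ccccc2)cc1
F7 | step 6 | 2-(ArB)ethanol | OCCc1cc(OCc2ccccc2)ccc1Cc1ccc(OCc2ccccc2)cc1
F8 | step 6 | 4-(benzyloxy)-2-(2-iodoethyl)-1-(PBB)benzene | ICCc1cc(OCc2ccccc2)ccc1Cc1ccc(OCc2ccccc2)cc1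
F9 | step 6 | 3-[4-(benzyloxy)phenyl]propanoyl chloride | ClC(=O)CCc1ccc(OCc2ccccc2)cc1
F10 | step 6 | [4-(benzyloxy)benzyl]ketene, 3-[4-(benzyloxy)phenyl]prop-1-en-1-one | O=C=CCc1ccc(OCc2ccccc2)cc1
F11 | step 6 | 4-(PBB)-3-ethoxycyclobut-2-en-1-one (racemic) | CCOC1=CC(=O)C1Cc1ccc(OCc2ccccc2)cc1
F12 | step 6 | [2-(ArB)ethyl]lithium | [Li]CCc1cc(OCc2ccccc2)ccc1Cc1ccc(OCc2ccccc2)cc1
F13 | step 6 | 4-(PBB)-3-ethoxy-1-[2-(ArB)ethyl]cyclobut-2-en-1-ol (diastereomer mixture) | CCOC1=CC(O)(CCc2cc(OCc3ccccc3)ccc2Cc2ccc(OCc3ccccc3)cc2)C1Cc1ccc(OCc2ccccc2)cc1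
F14 | step 8 | methyl [4-(benzyloxy)phenyl]acetate | COC(=O)Cc1ccc(OCc2ccccc2)cc1
F15 | step 8 | lithium 3-[4-(benzyloxy)phenyl]-1,1-dibromoprop-1-en-2-olate | [Li]OC(Cc1ccc(OCc2ccccc2)cc1)=C(Br)Br
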